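The ten-membered ring is cut at C5–C6 (cyclodeca[b]furan locants: C4 carries the ester, C5 is the ring CH2, C6 the methyl carbinol). The key step exploits the aldol relationship O–C4–C5–C6–O of that ring. With C4 as a ketone, SmI2 turns a bromomethyl ketone into a regiodefined samarium enolate that adds to the C6 methyl ketone. One operation closes the carbocycle and creates the quaternary carbinol inside a samarium chelate; the new hydroxyl then directs hydride to C4. The precursor is a trans-4-(bromoacetyl)-5-alkylbutanolide whose side chain holds the ring-cis trisubstituted alkene and a methyl ketone, assembled by Wittig–Still rearrangement and an Evans succinate aldol.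

Key step: step 11

Remark: bicyclic compounds use cyclodeca[b]furan locants (O1, C2, C3, C3a, C4 to C11, C11a); the C3a descriptor switches between R and S with the C4 substituent while its spatial arrangement stays the same; simple deprotonation salts (alkoxides, amide anions, lithium enolates) are not numbered.

Step 1
Reactants: 1 2-bromoprop-2-en-1-ol
Product: 2 [(2-bromoprop-2-en-1-yl)oxy]tri(propan-2-yl)silane
Conditions: i-Pr3SiCl, imidazole, DMF, 0 °C to rt
Reagents that add atoms: chlorotri(propan-2-yl)silane, CC(C)[Si](Cl)(C(C)C)C(C)C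
Why: Silyl ether formation at the primary allylic alcohol; the bulky triisopropylsilyl group is chosen to resist anionic silyl migration in steps 2 and 3 and aqueous HBr in step 10.

Step 2
Reactants: 2 [(2-bromoprop-2-en-1-yl)oxy]tri(propan-2-yl)silane; 3 pent-4-enal
Product: 5 rac-2-({[tri(propan-2-yl)silyl]oxy}methyl)hepta-1,6-dien-3-ol, via vinyllithium 4 (not isolated)
Conditions: t-BuLi (2.1 equiv), Et2O, −78 °C; then 3, −78 °C; H2O
Reagents that add atoms: tert-butyllithium, [Li]C(C)(C)C (lithium kept only in intermediate 4)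
Why: Bromine–lithium exchange followed by 1,2-addition of the vinyllithium to the aldehyde; the carbinol centre is formed racemic and is erased in step 4.

Step 3
Reactants: 5 rac-2-({[tri(propan-2-yl)silyl]oxy}methyl)hepta-1,6-dien-3-ol
Product: 6 rac-tributyl({[2-({[tri(propan-2-yl)silyl]oxy}methyl)hepta-1,6-dien-3-yl]oxy}methyl)stannane
Conditions: KH, Bu3SnCH2I, 18-crown-6 (cat.), THF, 0 °C to rt
Reagents that add atoms: tributyl(iodomethyl)stannane, CCCC[Sn](CCCC)(CCCC)CI
Why: Williamson etherification of the potassium alkoxide with the iodomethylstannane prepares the substrate of the Wittig–Still rearrangement.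

Step 4
Reactants: 6 rac-tributyl({[2-({[tri(propan-2-yl)silyl]oxy}methyl)hepta-1,6-dien-3-yl]oxy}methyl)stannane
Product: 8 (3E)-3-({[tri(propan-2-yl)silyl]oxy}methyl)octa-3,7-dien-1-ol, via lithiomethyl ether 7 (not isolated)
Conditions: n-BuLi, THF, −78 °C; H2O
Reagents that add atoms: n-butyllithium, [Li]CCCC (lithium kept only in intermediate 7)
Why: Tin–lithium exchange triggers the [2,3]-sigmatropic Wittig–Still rearrangement, in which the carbinol substituent of a 2-substituted allyl ether sits pseudo-axial in the envelope transition state to avoid allylic 1,2-strain, so the butenyl chain should end cis to the new hydroxyethyl arm (E by the sequence rule, the ring-cis geometry of C9=C10 in the target).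

Step 5
Reactants: 8 (3E)-3-({[tri(propan-2-yl)silyl]oxy}methyl)octa-3,7-dien-1-ol
Product: 9 (3E)-3-({[tri(propan-2-yl)silyl]oxy}methyl)octa-3,7-dienal
Conditions: Dess–Martin periodinane, NaHCO3, CH2Cl2, 0 °C; used crude at once
Reagents that add atoms: none
Why: Dess–Martin oxidation under buffered, non-basic conditions should give the β,γ-unsaturated aldehyde without migration of the double bond into conjugation.

Step 6
Reactants: 10 (4R)-4-benzyl-1,3-oxazolidin-2-one; 11 methyl 4-chloro-4-oxobutanoate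
Product: 12 methyl 4-[(4R)-4-benzyl-2-oxo-1,3-oxazolidin-3-yl]-4-oxobutanoate
Conditions: n-BuLi, THF, −78 °C; then 11, −78 to 0 °C
Reagents that add atoms: none
Why: N-acylation of the lithiated oxazolidinone by the acid chloride (Evans imide formation).

Step 7
Reactants: 12 methyl 4-[(4R)-4-benzyl-2-oxo-1,3-oxazolidin-3-yl]-4-oxobutanoate; 9 (3E)-3-({[tri(propan-2-yl)silyl]oxy}methyl)octa-3,7-dienal
Product: 15 (4R)-4-benzyl-3-{[(2S,3R)-5-oxo-2-[(2E)-2-({[tri(propan-2-yl)silyl]oxy}methyl)hepta-2,6-dien-1-yl]oxolan-3-yl]carbonyl}-1,3-oxazolidin-2-one, via boron enolate 13 (not isolated), via aldol adduct 14 (not isolated)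
Conditions: Bu2BOTf, i-Pr2NEt, CH2Cl2, 0 °C; 9, −78 to 0 °C; pH 7 buffer, MeOH, H2O2; then PPTS (cat.), CH2Cl2, rt
Reagents that add atoms: dibutylboron triflate, CCCCB(CCCC)OS(=O)(=O)C(F)(F)F (boron and butyl groups kept only in intermediate 13)
Why: Evans syn-aldol reaction: the (Z)-boron enolate formed at the imide α-carbon adds through a Zimmerman–Traxler chair whose face is fixed by the (R)-benzyl auxiliary, setting the future C3a (R) and C11a (S), and the syn hydroxy ester then lactonises to the trans-disubstituted butanolide.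

Step 8
Reactants: 15 the lactone imide of step 7
Product: 16 (4R)-4-benzyl-3-{[(2S,3R)-5-oxo-2-[(2E)-6-oxo-2-({[tri(propan-2-yl)silyl]oxy}methyl)hept-2-en-1-yl]oxolan-3-yl]carbonyl}-1,3-oxazolidin-2-one
Conditions: PdCl2 (10 mol %), CuCl, O2 (1 atm), DMF/H2O (7:1), rt
Reagents that add atoms: water, O
Why: Tsuji–Wacker oxidation (hydroxypalladation by water, β-hydride elimination, reoxidation of palladium by CuCl/O2) is selective for the monosubstituted terminal alkene over the trisubstituted one and gives the methyl ketone.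

Step 9
Reactants: 16 the keto lactone imide of step 8
Product: 17 (2S,3R)-5-oxo-2-[(2E)-6-oxo-2-({[tri(propan-2-yl)silyl]oxy}methyl)hept-2-en-1-yl]oxolane-3-carboxylic acid
Conditions: LiOH, H2O2, THF/H2O (3:1), 0 °C; Na2SO3; HCl (aq) to pH 3
Reagents that add atoms: hydrogen peroxide, OO (one oxygen kept as the acid OH after sulfite reduction)
Why: Hydrolysis of the Evans imide by LiOOH, which attacks the exocyclic carbonyl selectively; the lactone, if opened, recloses on acidification and no stereocentre is touched.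

Step 10
Reactants: 17 the lactone acid of step 9
Product: 20 (4R,5S)-4-(bromoacetyl)-5-[(2E)-6-oxo-2-({[tri(propan-2-yl)silyl]oxy}methyl)hept-2-en-1-yl]oxolan-2-one, via mixed anhydride 18 (not isolated), via diazoketone 19 (not isolated)
Conditions: i-BuOCOCl, N-methylmorpholine, THF, −15 °C; CH2N2, Et2O, 0 °C; then 48% HBr (aq), 0 °C, 15 min
Reagents that add atoms: diazomethane, C=[N+]=[N-]; hydrogen bromide, Br; isobutyl chloroformate, CC(C)COC(Cl)=O (atoms kept only in intermediate 18)
Why: Acylation of diazomethane by the mixed anhydride (first stage of the Arndt–Eistert sequence) and Nierenstein-type hydrobromination of the diazoketone place the bromine regiospecifically on the future C5 under acidic conditions that do not enolise C3a.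

Step 11
Reactants: 20 (4R,5S)-4-(bromoacetyl)-5-[(2E)-6-oxo-2-({[tri(propan-2-yl)silyl]oxy}methyl)hept-2-en-1-yl]oxolan-2-one
Product: 22 (3aR,6R,9E,11aS)-6-hydroxy-6-methyl-10-({[tri(propan-2-yl)silyl]oxy}methyl)-3,3a,5,6,7,8,11,11a-octahydrocyclodeca[b]furan-2,4-dione, via samarium enolate 21 (not isolated)
Conditions: SmI2 (2.5 equiv), THF, −78 °C, 20 added over 4 h (final 0.003 M); NH4Cl (aq) at −78 °C; product used directly in step 12
Reagents that add atoms: samarium diiodide, I[Sm]I (samarium and iodine kept only in intermediate 21)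
Why: Two single-electron transfers from divalent samarium cleave the C–Br bond and give the trivalent samarium enolate 21 regiospecifically at C5, which adds to the C6 methyl ketone through a samarium-bridged chair-like (Zimmerman–Traxler) transition state; the resulting samarium aldolate chelate should hold the strained β-hydroxy ketone against retro-aldol cleavage until it is protonated. The closest known reaction type is the SmI2-mediated intramolecular Reformatsky-type aldol reaction of α-halo carbonyl compounds, which is used to close medium rings. The ten-membered carbocycle closes in the 10-(enolexo)-exo-trig mode, with the trans-fused butanolide and the ring-cis C9=C10 alkene keeping the two arms within reach. The new stereocentre C6 is controlled by C3a and C11a through the chelated transition state, in which the tether carbon C7 is expected pseudo-equatorial and the methyl pseudo-axial, placing the C6 oxygen cis to H-3a (6R). The step needs reduction of the α-bromo ketone in preference to the methyl ketone and the lactone, and aldol addition faster than proton transfer or attack on the lactone carbonyl (which would build a strained 2-oxabicyclo[2.2.1]heptane); the low temperature, the high dilution and the absence of HMPA or a proton source should secure this.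

Step 12
Reactants: 22 the ten-membered β-hydroxy ketone of step 11
Product: 23 (3aS,4S,6R,9E,11aS)-4,6-dihydroxy-6-methyl-10-({[tri(propan-2-yl)silyl]oxy}methyl)-3a,4,5,6,7,8,11,11a-octahydrocyclodeca[b]furan-2(3H)-one
Conditions: Me4NBH(OAc)3, MeCN/AcOH (1:1), −30 °C
Reagents that add atoms: none
Why: Evans–Saksena hydroxyl-directed reduction: the C6 hydroxyl binds the acetoxyborohydride and delivers hydride internally to C4, which should give the 4,6-anti (ring-trans) diol, i.e. 4S, under acidic conditions that suppress retro-aldol cleavage and lactone migration.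

Step 13
Reactants: 23 the 4,6-anti diol of step 12
Product: 26 (3aS,4S,6R,9E,11aS)-4,6-dihydroxy-6-methyl-3-methylidene-10-({[tri(propan-2-yl)silyl]oxy}methyl)-3a,4,5,6,7,8,11,11a-octahydrocyclodeca[b]furan-2(3H)-one, via Mannich base 24 (not isolated), via ammonium iodide 25 (not isolated)
Conditions: LiN(i-Pr)2 (4 equiv), THF, −78 °C; CH2=NMe2 I (Eschenmoser's salt), −78 to 0 °C; H2O; then MeI, MeOH, rt; NaHCO3 (aq), rt
Reagents that add atoms: N,N-dimethylmethyleneiminium iodide, C=[N+](C)C.[I-] (only its CH2 stays in 26); iodomethane, CI (methyl kept only in intermediate 25)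
Why: α-Methylenation by Mannich reaction of the lactone lithium enolate with Eschenmoser's salt, N-methylation and E1cB elimination of trimethylamine; fast enolisation at −78 °C deactivates the lactone carbonyl towards the neighbouring C4 alkoxide.

Step 14
Reactants: 27 (2E)-but-2-enal
Product: 28 (2Z)-2-iodobut-2-enal
Conditions: I2, K2CO3, DMAP (cat.), THF/H2O (1:1), rt
Reagents that add atoms: iodine, II
Why: α-Iodination of the enal by the DMAP-mediated addition–iodination–elimination sequence (Baylis–Hillman-type) should give the more stable Z isomer with iodine cis to the methyl group.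

Step 15
Reactants: 28 (2Z)-2-iodobut-2-enal
Product: 29 (2Z)-2-iodobut-2-en-1-ol
Conditions: NaBH4, CeCl3·7H2O, MeOH, 0 °C
Reagents that add atoms: none
Why: Luche 1,2-reduction of the enal leaves the vinyl iodide and the alkene geometry untouched.

Step 16
Reactants: 29 (2Z)-2-iodobut-2-en-1-ol
Product: 30 (2Z)-2-(hydroxymethyl)but-2-enoic acid
Conditions: CO (1 atm), Pd(OAc)2 (5 mol %), PPh3, K2CO3, DMF/H2O, 60 °C; HCl (aq) to pH 2
Reagents that add atoms: carbon monoxide, [C-]#[O+]; water, O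
Why: Palladium-catalysed hydroxycarbonylation (oxidative addition of the vinyl iodide to zerovalent palladium, CO insertion, hydrolysis of the acyl complex) proceeds with retention of alkene geometry, which places the carboxyl cis to the methyl group; a β-lactone formed by internal capture would be hydrolysed to the same acid.

Step 17
Reactants: 30 (2Z)-2-(hydroxymethyl)but-2-enoic acid
Product: 31 (2Z)-2-[(acetyloxy)methyl]but-2-enoic acid
Conditions: Ac2O, pyridine, CH2Cl2, 0 °C to rt; then THF/H2O, NaHCO3; acidify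
Reagents that add atoms: acetic anhydride, CC(=O)OC(C)=O
Why: Acetylation of the primary alcohol; a mixed anhydride formed at the carboxyl group is hydrolysed in the aqueous work-up.

Step 18
Reactants: 26 the α-methylene lactone diol of step 13; 31 (2Z)-2-[(acetyloxy)methyl]but-2-enoic acid
Product: 33 (3aR,4S,6R,9E,11aS)-6-hydroxy-6-methyl-3-methylidene-2-oxo-10-({[tri(propan-2-yl)silyl]oxy}methyl)-2,3,3a,4,5,6,7,8,11,11a-decahydrocyclodeca[b]furan-4-yl (2Z)-2-[(acetyloxy)methyl]but-2-enoate, via mixed anhydride 32 (not isolated)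
Conditions: 31, 2,4,6-trichlorobenzoyl chloride, Et3N, toluene, rt; then 26, toluene, 80 °C (no DMAP)
Reagents that add atoms: 2,4,6-trichlorobenzoyl chloride, O=C(Cl)c1c(Cl)cc(Cl)cc1Cl (atoms kept only in intermediate 32)
Why: Yamaguchi-type mixed-anhydride esterification run without a nucleophilic catalyst, as used for angelate esters, acylates the secondary C4 hydroxyl in preference to the tertiary C6 hydroxyl and avoids the Z-to-E isomerisation that DMAP would cause by reversible conjugate addition.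

Step 19
Reactants: 33 the silyl-protected ester of step 18
Product: 34 (3aR,4S,6R,9E,11aS)-6-hydroxy-10-(hydroxymethyl)-6-methyl-3-methylidene-2-oxo-2,3,3a,4,5,6,7,8,11,11a-decahydrocyclodeca[b]furan-4-yl (2Z)-2-[(acetyloxy)methyl]but-2-enoate
Conditions: HF·pyridine, pyridine, THF, 0 °C to rt
Reagents that add atoms: none
Why: Fluoride-mediated cleavage of the silyl ether under buffered conditions frees the primary allylic alcohol without touching the esters, the tertiary alcohol or the α-methylene lactone.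

Compound list
1 | 2-bromoprop-2-en-1-ol | C=C(Br)CO | starting material
2 | [(2-bromoprop-2-en-1-yl)oxy]tri(propan-2-yl)silane | C=C(Br)CO[Si](C(C)C)(C(C)C)C(C)C | intermediate
3 | pent-4-enal | C=CCCC=O | starting material
4 | [3-{[tri(propan-2-yl)silyl]oxy}prop-1-en-2-yl]lithium (vinyllithium) | [Li]C(=C)CO[Si](C(C)C)(C(C)C)C(C)C | intermediate (not isolated)
5 | rac-2-({[tri(propan-2-yl)silyl]oxy}methyl)hepta-1,6-dien-3-ol | C=C(CO[Si](C(C)C)(C(C)C)C(C)C)C(O)CCC=C | intermediate
6 | rac-tributyl({[2-({[tri(propan-2-yl)silyl]oxy}methyl)hepta-1,6-dien-3-yl]oxy}methyl)stannane | C=C(CO[Si](C(C)C)(C(C)C)C(C)C)C(OC[Sn](CCCC)(CCCC)CCCC)CCC=C | intermediate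
7 | rac-({[2-({[tri(propan-2-yl)silyl]oxy}methyl)hepta-1,6-dien-3-yl]oxy}methyl)lithium (lithiomethyl ether) | [Li]COC(CCC=C)C(=C)CO[Si](C(C)C)(C(C)C)C(C)C | intermediate (not isolated)
8 | (3E)-3-({[tri(propan-2-yl)silyl]oxy}methyl)octa-3,7-dien-1-ol (butenyl chain cis to the hydroxyethyl arm) | OCC/C(CO[Si](C(C)C)(C(C)C)C(C)C)=C\CCC=C | intermediate
9 | (3E)-3-({[tri(propan-2-yl)silyl]oxy}methyl)octa-3,7-dienal | O=CC/C(CO[Si](C(C)C)(C(C)C)C(C)C)=C\CCC=C | intermediate
10 | (4R)-4-benzyl-1,3-oxazolidin-2-one | O=C1OC[C@@H](Cc2ccccc2)N1 | starting material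
11 | methyl 4-chloro-4-oxobutanoate | COC(=O)CCC(Cl)=O | starting material
12 | methyl 4-[(4R)-4-benzyl-2-oxo-1,3-oxazolidin-3-yl]-4-oxobutanoate | COC(=O)CCC(=O)N1C(=O)OC[C@H]1Cc1ccccc1 | intermediate
13 | (Z)-dibutylboron enolate of 12, enolised at the imide α-carbon | CCCCB(CCCC)O/C(=C\CC(=O)OC)N1C(=O)OC[C@H]1Cc1ccccc1 | intermediate (not isolated)
14 | methyl (3R,4S,6E)-3-{[(4R)-4-benzyl-2-oxo-1,3-oxazolidin-3-yl]carbonyl}-4-hydroxy-6-({[tri(propan-2-yl)silyl]oxy}methyl)undeca-6,10-dienoate | COC(=O)C[C@H]([C@@H](O)C/C(CO[Si](C(C)C)(C(C)C)C(C)C)=C\CCC=C)C(=O)N1C(=O)OC[C@H]1Cc1ccccc1 | intermediate (not isolated)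
15 | (4R)-4-benzyl-3-{[(2S,3R)-5-oxo-2-[(2E)-2-({[tri(propan-2-yl)silyl]oxy}methyl)hepta-2,6-dien-1-yl]oxolan-3-yl]carbonyl}-1,3-oxazolidin-2-one (trans lactone) | C1C(=O)O[C@@H](C/C(CO[Si](C(C)C)(C(C)C)C(C)C)=C\CCC=C)[C@@H]1C(=O)N2C(=O)OC[C@H]2Cc3ccccc3 | intermediate
16 | (4R)-4-benzyl-3-{[(2S,3R)-5-oxo-2-[(2E)-6-oxo-2-({[tri(propan-2-yl)silyl]oxy}methyl)hept-2-en-1-yl]oxolan-3-yl]carbonyl}-1,3-oxazolidin-2-one | C1C(=O)O[C@@H](C/C(CO[Si](C(C)C)(C(C)C)C(C)C)=C\CCC(C)=O)[C@@H]1C(=O)N2C(=O)OC[C@H]2Cc3ccccc3 | intermediate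
17 | (2S,3R)-5-oxo-2-[(2E)-6-oxo-2-({[tri(propan-2-yl)silyl]oxy}methyl)hept-2-en-1-yl]oxolane-3-carboxylic acid | C1C(=O)O[C@@H](C/C(CO[Si](C(C)C)(C(C)C)C(C)C)=C\CCC(C)=O)[C@@H]1C(=O)O | intermediate
18 | mixed anhydride of 17 and isobutyl hydrogen carbonate | C1C(=O)O[C@@H](C/C(CO[Si](C(C)C)(C(C)C)C(C)C)=C\CCC(C)=O)[C@@H]1C(=O)OC(=O)OCC(C)C | intermediate (not isolated)
19 | (4R,5S)-4-(diazoacetyl)-5-[(2E)-6-oxo-2-({[tri(propan-2-yl)silyl]oxy}methyl)hept-2-en-1-yl]oxolan-2-one | C1C(=O)O[C@@H](C/C(CO[Si](C(C)C)(C(C)C)C(C)C)=C\CCC(C)=O)[C@@H]1C(=O)C=[N+]=[N-] | intermediate (not isolated)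
20 | (4R,5S)-4-(bromoacetyl)-5-[(2E)-6-oxo-2-({[tri(propan-2-yl)silyl]oxy}methyl)hept-2-en-1-yl]oxolan-2-one | C1C(=O)O[C@@H](C/C(CO[Si](C(C)C)(C(C)C)C(C)C)=C\CCC(C)=O)[C@@H]1C(=O)CBr | intermediate
21 | diiodosamarium enolate of the debrominated ketone from 20 (O-bound, terminal CH2) | C1C(=O)O[C@@H](C/C(CO[Si](C(C)C)(C(C)C)C(C)C)=C\CCC(C)=O)[C@@H]1C(=C)O[Sm](I)I | intermediate (not isolated)
22 | (3aR,6R,9E,11aS)-6-hydroxy-6-methyl-10-({[tri(propan-2-yl)silyl]oxy}methyl)-3,3a,5,6,7,8,11,11a-octahydrocyclodeca[b]furan-2,4-dione | C1C(=O)O[C@H]2C/C(CO[Si](C(C)C)(C(C)C)C(C)C)=C\CC[C@@](C)(O)CC(=O)[C@H]12 | intermediate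
23 | (3aS,4S,6R,9E,11aS)-4,6-dihydroxy-6-methyl-10-({[tri(propan-2-yl)silyl]oxy}methyl)-3a,4,5,6,7,8,11,11a-octahydrocyclodeca[b]furan-2(3H)-one | C1C(=O)O[C@H]2C/C(CO[Si](C(C)C)(C(C)C)C(C)C)=C\CC[C@@](C)(O)C[C@H](O)[C@H]12 | intermediate
24 | (3S,3aS,4S,6R,9E,11aS)-3-[(dimethylamino)methyl]-4,6-dihydroxy-6-methyl-10-({[tri(propan-2-yl)silyl]oxy}methyl)-3a,4,5,6,7,8,11,11a-octahydrocyclodeca[b]furan-2(3H)-one | CN(C)C[C@H]1C(=O)O[C@H]2C/C(CO[Si](C(C)C)(C(C)C)C(C)C)=C\CC[C@@](C)(O)C[C@H](O)[C@H]12 | intermediate (not isolated)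
25 | N-methyl ammonium iodide of 24 | C[N+](C)(C)C[C@H]1C(=O)O[C@H]2C/C(CO[Si](C(C)C)(C(C)C)C(C)C)=C\CC[C@@](C)(O)C[C@H](O)[C@H]12.[I-] | intermediate (not isolated)
26 | (3aS,4S,6R,9E,11aS)-4,6-dihydroxy-6-methyl-3-methylidene-10-({[tri(propan-2-yl)silyl]oxy}methyl)-3a,4,5,6,7,8,11,11a-octahydrocyclodeca[b]furan-2(3H)-one | C=C1C(=O)O[C@H]2C/C(CO[Si](C(C)C)(C(C)C)C(C)C)=C\CC[C@@](C)(O)C[C@H](O)[C@H]12 | intermediate
27 | (2E)-but-2-enal | C/C=C/C=O | starting material
28 | (2Z)-2-iodobut-2-enal | C/C=C(\I)C=O | intermediate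
29 | (2Z)-2-iodobut-2-en-1-ol | C/C=C(\I)CO | intermediate
30 | (2Z)-2-(hydroxymethyl)but-2-enoic acid | C/C=C(\C(=O)O)CO | intermediate
31 | (2Z)-2-[(acetyloxy)methyl]but-2-enoic acid | C/C=C(\C(=O)O)COC(C)=O | intermediate
32 | (2Z)-2-[(acetyloxy)methyl]but-2-enoic 2,4,6-trichlorobenzoic anhydride | C/C=C(\C(=O)OC(=O)c1c(Cl)cc(Cl)cc1Cl)COC(C)=O | intermediate (not isolated)
33 | (3aR,4S,6R,9E,11aS)-6-hydroxy-6-methyl-3-methylidene-2-oxo-10-({[tri(propan-2-yl)silyl]oxy}methyl)-2,3,3a,4,5,6,7,8,11,11a-decahydrocyclodeca[b]furan-4-yl (2Z)-2-[(acetyloxy)methyl]but-2-enoate | C=C1C(=O)O[C@H]2C/C(CO[Si](C(C)C)(C(C)C)C(C)C)=C\CC[C@@](C)(O)C[C@H](OC(=O)/C(=C\C)COC(C)=O)[C@H]12 | intermediate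
34 | (3aR,4S,6R,9E,11aS)-6-hydroxy-10-(hydroxymethyl)-6-methyl-3-methylidene-2-oxo-2,3,3a,4,5,6,7,8,11,11a-decahydrocyclodeca[b]furan-4-yl (2Z)-2-[(acetyloxy)methyl]but-2-enoate | C=C1C(=O)O[C@H]2C/C(CO)=C\CC[C@@](C)(O)C[C@H](OC(=O)/C(=C\C)COC(C)=O)[C@H]12 | target

Total step count: 19. Longest linear sequence: 14 steps (steps 1 to 5, 7 to 13, 18 and 19).

Steps most likely to fail

1. Step 11 (key step). The samarium enolate may be protonated before it cyclises (reductive debromination), may attack the lactone carbonyl, may oligomerise if the dilution is insufficient, or may add to the ketone with poor facial selectivity at C6. Fallback: from 20, reductive silylation (Zn, Me3SiCl, TMEDA, Et2O, 0 °C) should give the regiodefined trimethylsilyl enol ether F1. This is closed by a TiCl4-mediated intramolecular Mukaiyama aldol addition to the methyl ketone (CH2Cl2, −78 °C, high dilution), which runs through an open, non-chelated transition state and so has a different facial bias. The fallback comes back to the route at 22.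

2. Step 13. Translactonisation to the C4 oxygen by the neighbouring alkoxide and incomplete C-enolisation next to two lithium alkoxides may erode the methylenation. Fallback: from 23, both hydroxyls are capped (Me3SiOTf, 2,6-lutidine, CH2Cl2, −78 °C) to give the bis(trimethylsilyl) ether F2. Enolisation with LiN(i-Pr)2 and trapping with Eschenmoser's salt should give the Mannich base F3, MeI the ammonium iodide F4, and NaHCO3 the α-methylene lactone F5. PPTS in MeOH then removes both trimethylsilyl groups, and the fallback comes back to the route at 26.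

3. Step 18. Acyl transfer to the hindered C4 hydroxyl may be slower than Z-to-E isomerisation or loss of acetate from the activated acid. Fallback: from 22, chelation-controlled Narasaka–Prasad reduction (Et2BOMe, NaBH4, THF/MeOH, −78 °C) should give the 4,6-syn diol F6, the C4 epimer of 23. The methylenation sequence of step 13 then leads through the Mannich base F7 and the ammonium iodide F8 to the α-methylene lactone F9. A Mitsunobu esterification with acid 31 (PPh3, DIAD, toluene, 0 °C) activates the alcohol instead of the acid and installs the ester with inversion at C4, so the fallback comes back to the route at 33.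

Further compounds
F1 | step 11 | (4R,5S)-5-[(2E)-6-oxo-2-({[tri(propan-2-yl)silyl]oxy}methyl)hept-2-en-1-yl]-4-{1-[(trimethylsilyl)oxy]ethenyl}oxolan-2-one | C1C(=O)O[C@@H](C/C(CO[Si](C(C)C)(C(C)C)C(C)C)=C\CCC(C)=O)[C@@H]1C(=C)O[Si](C)(C)C
F2 | step 13 | (3aR,4S,6R,9E,11aS)-6-methyl-10-({[tri(propan-2-yl)silyl]oxy}methyl)-4,6-bis[(trimethylsilyl)oxy]-3a,4,5,6,7,8,11,11a-octahydrocyclodeca[b]furan-2(3H)-one | C1C(=O)O[C@H]2C/C(CO[Si](C(C)C)(C(C)C)C(C)C)=C\CC[C@@](C)(O[Si](C)(C)C)C[C@H](O[Si](C)(C)C)[C@H]12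
F3 | step 13 | (3S,3aR,4S,6R,9E,11aS)-3-[(dimethylamino)methyl]-6-methyl-10-({[tri(propan-2-yl)silyl]oxy}methyl)-4,6-bis[(trimethylsilyl)oxy]-3a,4,5,6,7,8,11,11a-octahydrocyclodeca[b]furan-2(3H)-one | CN(C)C[C@H]1C(=O)O[C@H]2C/C(CO[Si](C(C)C)(C(C)C)C(C)C)=C\CC[C@@](C)(O[Si](C)(C)C)C[C@H](O[Si](C)(C)C)[C@H]12
F4 | step 13 | N-methyl ammonium iodide of F3 | C[N+](C)(C)C[C@H]1C(=O)O[C@H]2C/C(CO[Si](C(C)C)(C(C)C)C(C)C)=C\CC[C@@](C)(O[Si](C)(C)C)C[C@H](O[Si](C)(C)C)[C@H]12.[I-]
F5 | step 13 | (3aR,4S,6R,9E,11aS)-6-methyl-3-methylidene-10-({[tri(propan-2-yl)silyl]oxy}methyl)-4,6-bis[(trimethylsilyl)oxy]-3a,4,5,6,7,8,11,11a-octahydrocyclodeca[b]furan-2(3H)-one | C=C1C(=O)O[C@H]2C/C(CO[Si](C(C)C)(C(C)C)C(C)C)=C\CC[C@@](C)(O[Si](C)(C)C)C[C@H](O[Si](C)(C)C)[C@H]12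
F6 | step 18 | (3aS,4R,6R,9E,11aS)-4,6-dihydroxy-6-methyl-10-({[tri(propan-2-yl)silyl]oxy}methyl)-3a,4,5,6,7,8,11,11a-octahydrocyclodeca[b]furan-2(3H)-one | C1C(=O)O[C@H]2C/C(CO[Si](C(C)C)(C(C)C)C(C)C)=C\CC[C@@](C)(O)C[C@@H](O)[C@H]12
F7 | step 18 | (3S,3aS,4R,6R,9E,11aS)-3-[(dimethylamino)methyl]-4,6-dihydroxy-6-methyl-10-({[tri(propan-2-yl)silyl]oxy}methyl)-3a,4,5,6,7,8,11,11a-octahydrocyclodeca[b]furan-2(3H)-one | CN(C)C[C@H]1C(=O)O[C@H]2C/C(CO[Si](C(C)C)(C(C)C)C(C)C)=C\CC[C@@](C)(O)C[C@@H](O)[C@H]12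
F8 | step 18 | N-methyl ammonium iodide of F7 | C[N+](C)(C)C[C@H]1C(=O)O[C@H]2C/C(CO[Si](C(C)C)(C(C)C)C(C)C)=C\CC[C@@](C)(O)C[C@@H](O)[C@H]12.[I-]
F9 | step 18 | (3aS,4R,6R,9E,11aS)-4,6-dihydroxy-6-methyl-3-methylidene-10-({[tri(propan-2-yl)silyl]oxy}methyl)-3a,4,5,6,7,8,11,11a-octahydrocyclodeca[b]furan-2(3H)-one | C=C1C(=O)O[C@H]2C/C(CO[Si](C(C)C)(C(C)C)C(C)C)=C\CC[C@@](C)(O)C[C@@H](O)[C@H]12
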